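The numbers of this flask are made up; the result is computed.

The constants set two takers against each other for the second substrate: the enzyme cycle and self-condensation.

    starting material + free enzyme ⇌ first complex (K1 = 200 M⁻¹, k1 = 15000 M⁻¹ s⁻¹)
    first complex → loaded enzyme + first product (k2 = 63 s⁻¹)
    second substrate + loaded enzyme ⇌ second complex (K3 = 190 M⁻¹, k3 = 95000 M⁻¹ s⁻¹)
    second complex → free enzyme + target (k4 = 110 s⁻¹)
    2 second substrate → self-condensation product (k5 = 0.12 M⁻¹ s⁻¹)

| setting | Friday's | Wednesday's | Tuesday's |
|---|---|---|---|
| starting material | 0.040 M | 0.060 M | 0.10 M |
| second substrate | 0.150 M | 0.150 M | 0.150 M |
| free enzyme | 10 µM | 10 µM | 10 µM |
| time | 5.0 min | 5.0 min | 5.0 min |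

- a step written with two of one species runs at k times the square of its concentration and takes two of it each time
- "hardly changes" means that all values lie within two and a half points (for a concentration: within two and a half percent of the largest)
- run time (Friday's): 5.0 min

* amount of target at the end, in percent of the starting material charged for Friday's, Wednesday's, Tuesday's, in this order
* how that number moves from the first to the last of them (rises all the way / falls, then rises / falls all the way / hardly changes / rises, then falls)

- On the first rung, in Friday's flask, loaded enzyme met second substrate in 7.02 × 10⁻⁵ s and free enzyme met starting material in 0.00167 s, both at the charge, and binding constant times charge came to 28 and 8.0, so I expected the complexes to be favoured at the start.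
- On the next rung, the two chemical steps took 0.0250 s per turn, slower than either meeting, so I let these steps set the pace and took the enzyme at a ceiling of 4.01 × 10⁻⁴ M s⁻¹.
- Higher up, self-condensation by this step alone had a first half-life of 27.8 s, far shorter than the 374 s the ceiling would need for the second substrate charged, so the enzyme could not count on the whole charge.
- On a further rung, Friday's starting material needed 99.9 s at the ceiling, inside the 5.0 min allowed.
- I named the crossover concentration, the level of second substrate at which self-condensation consumes it as fast as the ceiling: 0.0409 M.
- At each level, I took the enzyme's share as the ceiling over the sum of the ceiling and the self-condensation rate. Below the crossover that share lay between half and one, and above it between half and one of the ratio of ceiling to self-condensation rate.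
- Adding the share level by level, the upper sum was 0.0706 M and the lower sum half of that. Their middle gave 0.0529 M: the budget, the target the second substrate can pay for before self-condensation takes the rest.
- With the enzyme held at its ceiling, the budget does not depend on the starting material. Friday's 0.040 M lay under it, so I reckoned 100% with starting material as limiting reagent. Wednesday's 0.060 M lay over it, so I reckoned 88.2%, and I expected the row to fall.
- The forecast gave 99.8%, 82% and 51%, falls all the way, its Wednesday's figure lower than my 88.2%, holding that “that budget barely depends on the starting material”.
- The simulation gave 100%, 82.8% and 50.9%: falls all the way.
- In Friday's flask at 0.258 min, self-condensation used second substrate at 1.1 times the rate of the forward binding step, and with the budget of 0.0529 M above the 0.040 M charged, that flask ended with target at >99.9% and 3.9% of its second substrate left. In Tuesday's flask, the budget over the 0.10 M charged reads 52.9%, and the flask ended with second substrate at 0%, starting material at 49%, loaded enzyme at 100% of the catalyst and target at 50.9%.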